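Numbering (decalin): C1 carries the dienoic acid, C2 the butenyl group, then C3(Me)=C4, C4a, C5, C6, C7 (O), C8 (Me), C8a. Ring A is C1–C4, C4a, C8a. Ring B is C4a–C8a.
Retrosynthesis: cut the O–SO3H bond and the ester, then C1'=C2' of the side chain (cross metathesis), then C4a–C8a and C6–C7 together, then C8=C8a (olefination), C1–C2 ([3,3]), C2–C3 (cross-coupling) and C3=C4 (Wittig).
Enabling feature: in ring B the C7 carbinol is 1,3 to C5, and C8a is 1,3 to C7. A temporary ketone at C5 therefore makes C4a and C6 its two α-carbons (C4a is also allylic to the ring A alkene C3=C4). C8a and C7 become the β-carbon and carbonyl carbon of a 2-methylenal, so one acyclic chain holds a bis-nucleophile and a bis-electrophile.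
Forward: two fragments are joined to a dienol, which is esterified and rearranged to the branched chain. The Z-enal and the ketone are unveiled, and one base treatment closes ring A and then ring B. The C5 ketone is then deleted, and the side chain and the sulfate are added.
Stereochemistry: (R)-but-3-yn-2-ol is the only chiral source. The chair Ireland–Claisen step transfers it to C1, C2 and the E-butenyl bond. C1 (A1,3 strain), the Z-enal geometry and lithium-bridged chair transition states then set C8a, C4a, C8 and C7.

Key step: step 14

Assumption: the target is taken as drawn, as the free hydrogen sulfate and carboxylic acid. It is liberated from its salt only in the last operation and would be stored as a salt.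

Step 1
Reactants: 1 ethyl 2-(2-methyl-1,3-dioxolan-2-yl)acetate
Product: 2 2-(2-methyl-1,3-dioxolan-2-yl)acetaldehyde
Conditions: DIBAL-H (1.05 equiv), CH2Cl2, −78 °C; aq. Rochelle salt
Reagents that add atoms: none
Why: Partial ester reduction with DIBAL-H stops at the aluminium hemiacetal at −78 °C and releases the aldehyde on work-up, and the ketal is inert.

Step 2
Reactants: 2 2-(2-methyl-1,3-dioxolan-2-yl)acetaldehyde
Product: 3 2-[(2Z)-3-iodobut-2-en-1-yl]-2-methyl-1,3-dioxolane
Conditions: EtPPh3I, n-BuLi, THF; I2, −78 °C; NaHMDS, −20 °C; then 2, −78 °C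
Reagents that add atoms: ethyltriphenylphosphonium iodide CC[P+](c1ccccc1)(c1ccccc1)c1ccccc1.[I-]; iodine II
Why: The Stork–Zhao-type Wittig olefination with (1-iodoethylidene)triphenylphosphorane should give the (Z)-2-iodo-2-alkene from an aliphatic aldehyde, which fixes the later C3=C4 geometry (C4a cis to the carbon that will carry C2).

Step 3
Reactants: 4 (R)-but-3-yn-2-ol
Product: 5 (R)-3-(tert-butyldimethylsilyloxy)but-1-yne
Conditions: TBSCl, imidazole, CH2Cl2, rt
Reagents that add atoms: tert-butyldimethylsilyl chloride CC(C)(C)[Si](C)(C)Cl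
Why: Standard silyl ether formation masks the alcohol for the organoaluminium step and does not touch the stereocentre.

Step 4
Reactants: 5 (R)-3-(tert-butyldimethylsilyloxy)but-1-yne; 3 2-[(2Z)-3-iodobut-2-en-1-yl]-2-methyl-1,3-dioxolane
Product: 7 tert-butyldimethylsilyl ether of (2R,3E,5Z)-3,5-dimethyl-7-(2-methyl-1,3-dioxolan-2-yl)hepta-3,5-dien-2-ol, via alkenylalane 6 (not isolated)
Conditions: Me3Al, Cp2ZrCl2 (cat.), ClCH2CH2Cl, rt; volatiles off; then 3, Pd(PPh3)4 (cat.), ZnCl2 (cat.), THF, rt
Reagents that add atoms: trimethylaluminium C[Al](C)C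
Why: Zirconium-catalysed syn-carboalumination puts methyl and aluminium cis, and the Negishi cross-coupling keeps the geometry of both sp2 partners, so the (3E,5Z)-diene should result.

Step 5
Reactants: 7 tert-butyldimethylsilyl ether of the dienol
Product: 8 (2R,3E,5Z)-3,5-dimethyl-7-(2-methyl-1,3-dioxolan-2-yl)hepta-3,5-dien-2-ol
Conditions: TBAF, THF, 0 °C to rt
Reagents that add atoms: none
Why: Fluoride-induced desilylation frees the allylic alcohol without affecting the ketal or the diene.

Step 6
Reactants: 8 (2R,3E,5Z)-3,5-dimethyl-7-(2-methyl-1,3-dioxolan-2-yl)hepta-3,5-dien-2-ol; 9 but-3-enoic acid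
Product: 10 but-3-enoate ester of dienol 8
Conditions: DCC, DMAP (cat.), CH2Cl2, −20 to 0 °C
Reagents that add atoms: none
Why: Steglich esterification acylates the secondary allylic alcohol with retention, and the low temperature and catalytic DMAP should keep the acid from isomerising to the crotonate.

Step 7
Reactants: 10 but-3-enoate ester of dienol 8
Product: 13 (2R,3R,4E)-2-ethenyl-4-methyl-3-[(2Z)-4-(2-methyl-1,3-dioxolan-2-yl)but-2-en-2-yl]hex-4-enoic acid, via silyl ketene acetal 11 (not isolated), via trimethylsilyl ester 12 (not isolated)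
Conditions: LDA, THF–DMPU, −78 °C; TMSCl; −78 °C to rt; aq. NH4Cl
Reagents that add atoms: chlorotrimethylsilane C[Si](C)(C)Cl
Why: In the Ireland–Claisen rearrangement the polar cosolvent should give the Z-silyl ketene acetal (vinyl cis to OSiMe3); the chair transition state with the carbinol methyl equatorial then carries the R centre over to C2, sets C1 relative to C2, and gives the E-butenyl bond.

Step 8
Reactants: 13 the hexenoic acid
Product: 14 primary alcohol obtained from acid 13 (CH2OH in place of CO2H and stereocentres unchanged)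
Conditions: LiAlH4, Et2O, 0 °C
Reagents that add atoms: none
Why: Hydride reduction of the carboxylic acid leaves the isolated alkenes, the ketal and both stereocentres untouched.

Step 9
Reactants: 14 the primary alcohol
Product: 15 α-vinyl aldehyde obtained from alcohol 14 (CHO = future C8a)
Conditions: Dess–Martin periodinane, CH2Cl2, 0 °C; used at once
Reagents that add atoms: none
Why: Dess–Martin oxidation is fast and nearly neutral, which should avoid epimerisation at C1 and migration of the vinyl group into conjugation.

Step 10
Reactants: 15 the α-vinyl aldehyde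
Product: 16 methyl (Z)-2-methylenoate obtained from aldehyde 15 (CO2Me cis to C1)
Conditions: (CF3CH2O)2P(O)CH(CH3)CO2Me, KHMDS, 18-crown-6, THF, −78 °C
Reagents that add atoms: methyl 2-[bis(2,2,2-trifluoroethoxy)phosphoryl]propanoate COC(=O)C(C)P(=O)(OCC(F)(F)F)OCC(F)(F)F
Why: The Still–Gennari olefination gives Z-trisubstituted enoates from α-branched aldehydes under kinetic control at −78 °C, where the aldehyde is not enolised.

Step 11
Reactants: 16 the (Z)-enoate
Product: 17 (Z)-allylic alcohol obtained from enoate 16
Conditions: DIBAL-H (2.2 equiv), CH2Cl2, −78 °C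
Reagents that add atoms: none
Why: DIBAL-H reduces the enoate 1,2 to the allylic alcohol with retention of the Z geometry, and the ketal is inert.

Step 12
Reactants: 17 the (Z)-allylic alcohol
Product: 18 β,γ-unsaturated methyl ketone bearing the (Z)-allylic alcohol
Conditions: PPTS (cat.), THF–H2O, 40 °C
Reagents that add atoms: water O
Why: Mild acid-catalysed ketal hydrolysis unveils the temporary C5 ketone under conditions too weak to move the C3=C4 bond into conjugation.

Step 13
Reactants: 18 the keto alcohol
Product: 19 acyclic keto (Z)-enal (methyl ketone C5 and C6; enal C7, C8 and C8a)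
Conditions: activated MnO2, CH2Cl2, rt, dark
Reagents that add atoms: none
Why: Manganese dioxide oxidises only the allylic alcohol and is known to preserve Z-enal geometry.

Step 14
Reactants: 19 acyclic keto (Z)-enal
Product: 22 cis-fused ketol (C5 ketone; C7 axial hydroxyl; C4a, C8a, C8 and C7 as in the target; vinyl at C1), via lithium dienolate 20 (not isolated), via monocyclic keto aldehyde 21 (not isolated)
Conditions: LDA (1.0 equiv), THF, −78 to −40 °C, high dilution; AcOH in THF, −78 °C
Reagents that add atoms: lithium diisopropylamide CC(C)[N-]C(C)C.[Li+]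
Why: LDA removes the doubly activated C4a–H (α to the temporary C5 ketone and allylic to C3=C4) to give the Z(O)-lithium dienolate 20, whose α-carbon C4a adds to C8a of the enal (intramolecular Michael addition); the aldehyde enolate so formed is protonated through a six-membered relay by the C6 methyl group and the new C6 enolate adds to C7 (aldol addition), which is the Michael–aldol α,α'-annulation ([3+3]) known for fusing ketones with 2-methylacrolein. Ring A closes 6-exo-trig at the acceptor with the Z C3=C4 bond inside the new ring, and ring B closes 6-(enolexo)-exo-trig. C8a is controlled by A(1,3) strain, which holds C1–H in the plane of the trisubstituted enal so that the tethered nucleophile reaches only the face that puts C8 trans to the C1 vinyl group. C4a is controlled by the lithium-bridged closed transition state, in which O5–Li–O7 can form only when the enolate lies over the formyl group, and because the enal is Z (CHO cis to C1) this places C5 pseudo-axial and cis to C8, which is the cis ring fusion. C8 stays epimerisable as an α-formyl centre until the aldol step, which should drain the epimer with an equatorial methyl group through a chair in which lithium bridges O5 and O7, giving the axial C7 alkoxide cis to that methyl group. The step needs 1,4- over 1,2-addition and attack by C4a rather than C6 or C3, which ring size secures (six-membered closure against eight-, ten- and four-membered ones), and one equivalent of base with a cold acidic quench should keep 22 from being enolised toward C4a.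

Step 15
Reactants: 22 cis-fused ketol
Product: 23 C5 tosylhydrazone of ketol 22
Conditions: TsNHNH2, THF–EtOH, rt
Reagents that add atoms: p-toluenesulfonyl hydrazide Cc1ccc(cc1)S(=O)(=O)NN
Why: Hydrazone condensation at room temperature without added acid or base should derivatise the only ketone without retro-aldol cleavage or epimerisation at C4a.

Step 16
Reactants: 23 the tosylhydrazone
Product: 25 cis-fused bicyclic alcohol (C5 now CH2; C7 hydroxyl; vinyl at C1), via alkyl diazene 24 (not isolated)
Conditions: catecholborane (3 equiv), CHCl3, −10 °C; NaOAc·3H2O, reflux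
Reagents that add atoms: none
Why: The Kabalka variant of the Caglioti reduction adds hydride to C=N, then loses sulfinate and nitrogen, which deletes the helper ketone; the diazene is homoallylic so no alkene transposition is possible, and uncatalysed catecholborane is too slow to hydroborate the alkenes.

Step 17
Reactants: 25 cis-fused bicyclic alcohol; 26 methyl (2E)-penta-2,4-dienoate
Product: 27 methyl (2E,4E)-dienoate with free C7 hydroxyl (methyl ester of the desulfated target)
Conditions: Hoveyda–Grubbs II (cat.), 26 (3 equiv), CH2Cl2, 40 °C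
Reagents that add atoms: none
Why: Ene–diene cross metathesis engages only the monosubstituted vinyl group of 25 and the terminal alkene of 26 (all other alkenes are trisubstituted or electron-poor) and should give the E-configured new bond.

Step 18
Reactants: 27 the hydroxy dienoate
Product: 28 pyridinium salt of the C7 sulfate monoester of 27
Conditions: SO3·pyridine, pyridine, 40 °C
Reagents that add atoms: sulfur trioxide pyridine complex [O-]S(=O)(=O)[n+]1ccccc1
Why: O-Sulfation with the SO3–pyridine complex converts the only hydroxyl group with retention at C7, and the ester blocks mixed-anhydride formation at the acid terminus.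

Step 19
Reactants: 28 the pyridinium sulfate
Product: 30 (2E,4E)-5-[(1S,2R,4aS,7S,8R,8aR)-2-[(E)-but-2-en-2-yl]-3,8-dimethyl-7-(sulfooxy)-1,2,4a,5,6,7,8,8a-octahydronaphthalen-1-yl]penta-2,4-dienoic acid, via dilithium salt 29 (not isolated)
Conditions: LiOH, THF–MeOH–H2O, rt; 1 M HCl to pH 1, 0 °C, n-BuOH extraction
Reagents that add atoms: lithium hydroxide [Li+].[OH-]
Why: Saponification cleaves the methyl ester while the sulfate monoester anion resists hydroxide, and brief cold acidification gives the free diacid.

Compound list
1 | ethyl 2-(2-methyl-1,3-dioxolan-2-yl)acetate | CCOC(=O)CC1(C)OCCO1 | starting material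
2 | 2-(2-methyl-1,3-dioxolan-2-yl)acetaldehyde | O=CCC1(C)OCCO1 | intermediate
3 | 2-[(2Z)-3-iodobut-2-en-1-yl]-2-methyl-1,3-dioxolane | C/C(I)=C/CC1(C)OCCO1 | intermediate
4 | (R)-but-3-yn-2-ol | C[C@@H](O)C#C | starting material
5 | (R)-3-(tert-butyldimethylsilyloxy)but-1-yne | C[C@@H](O[Si](C)(C)C(C)(C)C)C#C | intermediate
6 | dimethyl[(1E,3R)-3-(tert-butyldimethylsilyloxy)-2-methylbut-1-en-1-yl]alane (not isolated) | C[C@@H](O[Si](C)(C)C(C)(C)C)/C(C)=C/[Al](C)C | intermediate
7 | tert-butyldimethylsilyl ether of dienol 8 | C[C@@H](O[Si](C)(C)C(C)(C)C)/C(C)=C/C(C)=C\CC1(C)OCCO1 | intermediate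
8 | (2R,3E,5Z)-3,5-dimethyl-7-(2-methyl-1,3-dioxolan-2-yl)hepta-3,5-dien-2-ol | C[C@@H](O)/C(C)=C/C(C)=C\CC1(C)OCCO1 | intermediate
9 | but-3-enoic acid | C=CCC(=O)O | starting material
10 | but-3-enoate ester of 8 | C[C@@H](OC(=O)CC=C)/C(C)=C/C(C)=C\CC1(C)OCCO1 | intermediate
11 | Z-trimethylsilyl ketene acetal of 10, vinyl cis to OSiMe3 (not isolated) | C[C@@H](O/C(O[Si](C)(C)C)=C/C=C)/C(C)=C/C(C)=C\CC1(C)OCCO1 | intermediate
12 | trimethylsilyl ester of 13 (not isolated) | C/C=C(\C)[C@H](/C(C)=C\CC1(C)OCCO1)[C@@H](C=C)C(=O)O[Si](C)(C)C | intermediate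
13 | (2R,3R,4E)-2-ethenyl-4-methyl-3-[(2Z)-4-(2-methyl-1,3-dioxolan-2-yl)but-2-en-2-yl]hex-4-enoic acid | C/C=C(\C)[C@H](/C(C)=C\CC1(C)OCCO1)[C@@H](C=C)C(=O)O | intermediate
14 | primary alcohol from 13 | C/C=C(\C)[C@H](/C(C)=C\CC1(C)OCCO1)[C@@H](C=C)CO | intermediate
15 | α-vinyl aldehyde from 14 | C/C=C(\C)[C@H](/C(C)=C\CC1(C)OCCO1)[C@@H](C=C)C=O | intermediate
16 | methyl (Z)-2-methylenoate from 15 | C/C=C(\C)[C@H](/C(C)=C\CC1(C)OCCO1)[C@@H](C=C)/C=C(/C)C(=O)OC | intermediate
17 | (Z)-allylic alcohol from 16 | C/C=C(\C)[C@H](/C(C)=C\CC1(C)OCCO1)[C@@H](C=C)/C=C(/C)CO | intermediate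
18 | keto (Z)-allylic alcohol | C/C=C(\C)[C@H](/C(C)=C\CC(C)=O)[C@@H](C=C)/C=C(/C)CO | intermediate
19 | acyclic keto (Z)-enal | C/C=C(\C)[C@H](/C(C)=C\CC(C)=O)[C@@H](C=C)/C=C(/C)C=O | intermediate
20 | Z(O)-lithium dienolate of 19 (not isolated) | C/C=C(\C)[C@H](/C(C)=C\C=C(\C)O[Li])[C@@H](C=C)/C=C(/C)C=O | intermediate
21 | monocyclic keto aldehyde, ring A closed, acetyl and 1-formylethyl groups cis, drawn neutral, C8 not fixed (not isolated) | C/C=C(\C)[C@@H]1C(C)=C[C@@H](C(C)=O)[C@@H](C(C)C=O)[C@@H]1C=C | intermediate
22 | cis-fused ketol | C/C=C(\C)[C@@H]1C(C)=C[C@H]2C(=O)C[C@H](O)[C@H](C)[C@H]2[C@@H]1C=C | intermediate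
23 | C5 tosylhydrazone of 22 | C/C=C(\C)[C@@H]1C(C)=C[C@H]2C(=NNS(=O)(=O)c3ccc(C)cc3)C[C@H](O)[C@H](C)[C@H]2[C@@H]1C=C | intermediate
24 | C5 alkyl diazene (not isolated) | C/C=C(\C)[C@@H]1C(C)=C[C@H]2C(N=N)C[C@H](O)[C@H](C)[C@H]2[C@@H]1C=C | intermediate
25 | cis-fused bicyclic alcohol with vinyl at C1 | C/C=C(\C)[C@@H]1C(C)=C[C@H]2CC[C@H](O)[C@H](C)[C@H]2[C@@H]1C=C | intermediate
26 | methyl (2E)-penta-2,4-dienoate | C=C/C=C/C(=O)OC | starting material
27 | methyl (2E,4E)-dienoate with free C7 hydroxyl | C/C=C(\C)[C@@H]1C(C)=C[C@H]2CC[C@H](O)[C@H](C)[C@H]2[C@@H]1/C=C/C=C/C(=O)OC | intermediate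
28 | pyridinium salt of the C7 sulfate of 27 | C/C=C(\C)[C@@H]1C(C)=C[C@H]2CC[C@H](OS(=O)(=O)[O-])[C@H](C)[C@H]2[C@@H]1/C=C/C=C/C(=O)OC.c1cc[nH+]cc1 | intermediate
29 | dilithium carboxylate sulfate (not isolated) | C/C=C(\C)[C@@H]1C(C)=C[C@H]2CC[C@H](OS(=O)(=O)[O-])[C@H](C)[C@H]2[C@@H]1/C=C/C=C/C(=O)[O-].[Li+].[Li+] | intermediate
30 | CNP0450810.2 | C/C=C(\C)[C@@H]1C(C)=C[C@H]2CC[C@H](OS(=O)(=O)O)[C@H](C)[C@H]2[C@@H]1/C=C/C=C/C(=O)O | target

Total step count: 19. Longest linear sequence: 18 steps (steps 1, 2 and 4–19).

Steps most likely to fail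

Step 14. The Michael closure may follow the sterically easier pseudo-equatorial course and give the trans ring fusion. The product may also be enolised toward C4a, which would lose the ring-fusion centre and move the C3=C4 bond into conjugation. The fallback sets out from 19 and comes back at 22. The ketone is silylated (TBSOTf, Et3N) to the tert-butyldimethylsilyl dienol ether F1. A triflimide-catalysed intramolecular (2+2) Michael–aldol closure onto the enal then gives the cis-fused silyloxy cyclobutane carbaldehyde F2. Only the cis-disposed Michael adduct can close a four-membered ring onto the six-membered ring, so the reversible first bond formation is funnelled into the cis C4a/C8a relationship. Buffered fluoride then opens the β-silyloxy aldehyde by retro-aldol cleavage of C5–C8 to 21. A proline-catalysed 6-enolexo aldolisation under neutral conditions gives 22.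

Step 7. The ketene acetal geometry of the but-3-enoate may be poorly controlled, so that C1 and C2 form as a mixture, or the dienolate may drift to the crotonate. The fallback sets out from 10 and comes back at 13. Soft enolisation with dibutylboron triflate and Hünig's base at −78 °C gives the dibutylboron ketene acetal F3. Its Z(O) geometry is set by the boron reagent and the amine, not by the solvent. It rearranges on warming to the dibutylboryl ester F4, and aqueous work-up releases 13.

Step 17. The hindered vinyl group next to two ring stereocentres may initiate slowly, and the dienoate may be consumed by self-metathesis. The fallback sets out from 25 and comes back at 27. Cross metathesis with the more reactive crotonaldehyde gives the (E)-enal F5, and a Wittig reaction with methyl (triphenylphosphoranylidene)acetate adds the second E double bond.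

Further compounds
F1 | step 14 | tert-butyldimethylsilyl dienol ether of 19 | C/C=C(\C)[C@H](/C(C)=C\C=C(\C)O[Si](C)(C)C(C)(C)C)[C@@H](C=C)/C=C(/C)C=O
F2 | step 14 | cis-fused silyloxy cyclobutane carbaldehyde (bonds C4a–C8a and C5–C8; C5 and C8 not fixed) | C/C=C(\C)[C@@H]1C(C)=C[C@@H]2[C@H]([C@@H]1C=C)C(C)(C=O)C2(C)O[Si](C)(C)C(C)(C)C
F3 | step 7 | dibutylboron ketene acetal of 10 | C[C@@H](O/C(OB(CCCC)CCCC)=C/C=C)/C(C)=C/C(C)=C\CC1(C)OCCO1
F4 | step 7 | dibutylboryl ester of 13 | C/C=C(\C)[C@H](/C(C)=C\CC1(C)OCCO1)[C@@H](C=C)C(=O)OB(CCCC)CCCC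
F5 | step 17 | (E)-enal from 25 | C/C=C(\C)[C@@H]1C(C)=C[C@H]2CC[C@H](O)[C@H](C)[C@H]2[C@@H]1/C=C/C=O
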